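**Retrosynthetic overview**
1. The C6-prenyl group comes from an aromatic Claisen shift of a 5-O-(1,1-dimethylallyl) ether. The prenyl unit therefore enters as a C–O bond, and that oxygen fixes its position.
2. The pyranone (ring C) comes from O1–C2 acyl transfer plus C3=C4 condensation. The partners are a salicylaldehyde with only one free ortho-OH and 6-hydroxybenzofuran-2(3H)-one, which brings ring B and releases 2'-OH.
3. Key disconnection: ArO–C(CH3)2CH=CH2 goes back to symmetric 2,6-dihydroxy-4-methoxybenzaldehyde plus 3-methylbuta-1,2-diene (new Pd–H O–H addition). This bond distinguishes O5 from O1.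
4. The aldehyde comes from 2,4,6-trihydroxybenzaldehyde by para-selective O-methylation. The lactone comes from 2,4-dimethoxyphenylacetic acid.
5. Ring order: rings A and B are bought. The temporary five-membered lactone on ring B is closed first, and ring C is closed last at its expense.

Assumption: the target has no stereocentre, no stereogenic double bond (the prenyl alkene is gem-dimethyl) and no hindered axis. It is achiral, so no enantiocontrol is needed.

**Step 1**
Reactants: 1 2,4,6-trihydroxybenzaldehyde
Product: 2 2,6-dihydroxy-4-methoxybenzaldehyde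
Conditions: Me2SO4 (1.0 equiv), K2CO3 (1.0 equiv), acetone, 0 °C to rt, 12 h
Reagents that add atoms: dimethyl sulfate, COS(=O)(=O)OC
Why: Williamson O-methylation with one equivalent of base and a hard methyl donor goes to the 4-OH, which is the most acidic phenol (para vinylogous acid) and the only one not hydrogen-bonded to the formyl oxygen.

**Step 2**
Reactants: 2 2,6-dihydroxy-4-methoxybenzaldehyde; 3 3-methylbuta-1,2-diene
Product: 4 2-hydroxy-4-methoxy-6-[(2-methylbut-3-en-2-yl)oxy]benzaldehyde
Conditions: Pd(PPh3)4 (5 mol %), 3 (1.2 equiv), THF, 0 °C to 25 °C, Ar, stopped at full mono-conversion; work-up below 30 °C, Et3N-washed silica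
Reagents that add atoms: none
Why: Proposed new method: by-product-free O–H addition of a chelated phenol across 3-methylbuta-1,2-diene (reverse O-prenylation), in which phenol 2, a vinylogous carboxylic acid of pKa about 8, protonates zerovalent palladium to a divalent palladium hydride, hydropalladation of the unsubstituted allene C=C places H on the central carbon and gives the 1,1-dimethyl-π-allyl palladium phenoxide ion pair, and the phenoxide oxygen attacks the more substituted, more cationic terminus under kinetic control to give the tertiary ether; the addition should stop at the mono-ether because the remaining OH is then fully chelated, less acidic and more crowded, and the roughly 50 kJ/mol by which the cumulene lies above isoprene makes the addition exergonic where isoprene itself would be about thermoneutral; the closest known reaction types are the metal-catalysed hydrocarboxylation and hydroalkoxylation of allenes to branched allylic esters and ethers, and the Tsuji–Trost O-alkylation of phenols with tertiary 2-methylbut-3-en-2-yl carbonates, which passes through the same ion pair; no stereocentre is formed.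

**Step 3**
Reactants: 5 2,4-dimethoxyphenylacetic acid
Product: 7 6-hydroxybenzofuran-2(3H)-one, via 2,4-dihydroxyphenylacetic acid 6 (not isolated)
Conditions: 48 % aq HBr, AcOH, reflux, 6 h; concentrate; TsOH·H2O (2 mol %), toluene, Dean–Stark, 2 h
Reagents that add atoms: none
Why: HBr cleaves both aryl methyl ethers by SN2 attack of bromide on the protonated ethers, and the ortho-hydroxy acid then closes by acid-catalysed lactonisation (intramolecular Fischer esterification) driven by azeotropic water removal.

**Step 4**
Reactants: 4 2-hydroxy-4-methoxy-6-[(2-methylbut-3-en-2-yl)oxy]benzaldehyde; 7 6-hydroxybenzofuran-2(3H)-one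
Product: 10 5-hydroxy-3-(2,4-dihydroxyphenyl)-7-methoxy-6-(3-methylbut-2-en-1-yl)-2H-chromen-2-one (target), via aryl ester 8 (not isolated), via 5-O-(1,1-dimethylallyl)coumarin 9 (not isolated)
Conditions: 7 (1.2 equiv), Et3N (30 mol %), DMAP (10 mol %), 4 Å MS, 1,4-dioxane, 40 °C, 24 h, Ar; then AcOH (50 mol %), 100 °C, 5 h
Reagents that add atoms: none
Why: Perkin–Oglialoro-type transacylation moves the acyl group of the strained aryl lactone 7 onto the only free phenol of 4 (O1–C2 bond, releasing 2'-OH), intramolecular Knoevenagel condensation closes ring C on O1 because O5 is blocked, and after the base is neutralised the tertiary allyl aryl ether undergoes aromatic Claisen rearrangement to C6, the only open ortho carbon, with allyl inversion to the linear prenyl group and release of 5-OH; no stereocentre is formed.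

**Compound list**
1 | 2,4,6-trihydroxybenzaldehyde | O=Cc1c(O)cc(O)cc1O | starting material
2 | 2,6-dihydroxy-4-methoxybenzaldehyde | COc1cc(O)c(C=O)c(O)c1 | intermediate
3 | 3-methylbuta-1,2-diene | CC(C)=C=C | starting material
4 | 2-hydroxy-4-methoxy-6-[(2-methylbut-3-en-2-yl)oxy]benzaldehyde | COc1cc(O)c(C=O)c(OC(C)(C)C=C)c1 | intermediate
5 | 2,4-dimethoxyphenylacetic acid | COc1ccc(CC(=O)O)c(OC)c1 | starting material
6 | 2,4-dihydroxyphenylacetic acid | OC(=O)Cc1ccc(O)cc1O | intermediate (not isolated)
7 | 6-hydroxybenzofuran-2(3H)-one | O=C1Cc2ccc(O)cc2O1 | intermediate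
8 | 2-formyl-5-methoxy-3-[(2-methylbut-3-en-2-yl)oxy]phenyl (2,4-dihydroxyphenyl)acetate | COc1cc(OC(=O)Cc2ccc(O)cc2O)c(C=O)c(OC(C)(C)C=C)c1 | intermediate (not isolated)
9 | 3-(2,4-dihydroxyphenyl)-7-methoxy-5-[(2-methylbut-3-en-2-yl)oxy]-2H-chromen-2-one | COc1cc2oc(=O)c(-c3ccc(O)cc3O)cc2c(OC(C)(C)C=C)c1 | intermediate (not isolated)
10 | 5-hydroxy-3-(2,4-dihydroxyphenyl)-7-methoxy-6-(3-methylbut-2-en-1-yl)-2H-chromen-2-one | COc1cc2oc(=O)c(-c3ccc(O)cc3O)cc2c(O)c1CC=C(C)C | target

**Step count**
Total step count: 4. Steps 1, 2 and 4 form the main line, and step 3 is the side branch.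
Longest linear sequence: 3 steps (1 → 2 → 4 → 10).

**Three steps most likely to fail**

**Step 2 (the proposed new step).**
- Hydride formation from the phenol may be slow.
- Zerovalent palladium may re-ionise the product and leak to the linear O-prenyl ether, to C-prenylated aldehyde, or to isoprene plus 2.
- Some bis-ether may form.

The fallback uses known chemistry without π-allyl intermediates. It sets out from 2 and comes back at 4. Compound 2 is alkylated with 3-chloro-3-methylbut-1-yne (K2CO3, catalytic KI, acetone, 55 °C) to give 2-hydroxy-4-methoxy-6-[(2-methylbut-3-yn-2-yl)oxy]benzaldehyde F1. Its alkyne is then semi-hydrogenated (H2, 1 atm, Pd/CaCO3 poisoned with Pb(OAc)2, quinoline, EtOAc, rt) to give 4.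

**Step 4.**
- The hindered, electron-rich aldehyde may condense too slowly at 40 °C.
- The tertiary ether may lose isoprene.
- Residual base during the hot stage could let 2'-O open the lactone and let it re-close on the freed O5. That would give the 8-prenyl isomer.

The fallback sets out from 4 and from 6, which is isolated by stopping step 3 after the HBr stage. It comes back at 10. It uses an open-chain, protected acid, so 2'-O cannot take part in acyl transfer.

Compound 6 is persilylated (TBSCl, imidazole, DMF) to tert-butyldimethylsilyl [2,4-bis(tert-butyldimethylsilyloxy)phenyl]acetate F2. Only the silyl ester is cleaved (K2CO3, aqueous MeOH/THF, 0 °C) to give [2,4-bis(tert-butyldimethylsilyloxy)phenyl]acetic acid F3. Steglich esterification of 4 with F3 (EDC·HCl, DMAP, CH2Cl2, 0 °C) gives 2-formyl-5-methoxy-3-[(2-methylbut-3-en-2-yl)oxy]phenyl [2,4-bis(tert-butyldimethylsilyloxy)phenyl]acetate F4.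

Et3N at rt closes F4 by intramolecular Knoevenagel condensation to 3-[2,4-bis(tert-butyldimethylsilyloxy)phenyl]-7-methoxy-5-[(2-methylbut-3-en-2-yl)oxy]-2H-chromen-2-one F5. Base-free Claisen rearrangement in toluene at 110 °C gives 3-[2,4-bis(tert-butyldimethylsilyloxy)phenyl]-5-hydroxy-7-methoxy-6-(3-methylbut-2-en-1-yl)-2H-chromen-2-one F6. Et3N·3HF in THF at rt then gives 10.

**Step 1.**
- Over-methylation, ortho-O-methylation or C-methylation of the phloroglucinol core may lower the yield.

The fallback sets out from 1 and comes back at 2. It replaces selective alkylation with exhaustive alkylation followed by chelation-directed dealkylation. Compound 1 is permethylated (excess Me2SO4, K2CO3, acetone, reflux) to 2,4,6-trimethoxybenzaldehyde F7. AlCl3 (5 equiv, CH2Cl2, reflux) then removes only the two methyl groups ortho to the formyl group and gives 2.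

**Further compounds**
F1 | step 2 | 2-hydroxy-4-methoxy-6-[(2-methylbut-3-yn-2-yl)oxy]benzaldehyde | COc1cc(O)c(C=O)c(OC(C)(C)C#C)c1
F2 | step 4 | tert-butyldimethylsilyl [2,4-bis(tert-butyldimethylsilyloxy)phenyl]acetate | CC(C)(C)[Si](C)(C)OC(=O)Cc1ccc(O[Si](C)(C)C(C)(C)C)cc1O[Si](C)(C)C(C)(C)C
F3 | step 4 | [2,4-bis(tert-butyldimethylsilyloxy)phenyl]acetic acid | OC(=O)Cc1ccc(O[Si](C)(C)C(C)(C)C)cc1O[Si](C)(C)C(C)(C)C
F4 | step 4 | 2-formyl-5-methoxy-3-[(2-methylbut-3-en-2-yl)oxy]phenyl [2,4-bis(tert-butyldimethylsilyloxy)phenyl]acetate | COc1cc(OC(=O)Cc2ccc(O[Si](C)(C)C(C)(C)C)cc2O[Si](C)(C)C(C)(C)C)c(C=O)c(OC(C)(C)C=C)c1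
F5 | step 4 | 3-[2,4-bis(tert-butyldimethylsilyloxy)phenyl]-7-methoxy-5-[(2-methylbut-3-en-2-yl)oxy]-2H-chromen-2-one | COc1cc2oc(=O)c(-c3ccc(O[Si](C)(C)C(C)(C)C)cc3O[Si](C)(C)C(C)(C)C)cc2c(OC(C)(C)C=C)c1
F6 | step 4 | 3-[2,4-bis(tert-butyldimethylsilyloxy)phenyl]-5-hydroxy-7-methoxy-6-(3-methylbut-2-en-1-yl)-2H-chromen-2-one | COc1cc2oc(=O)c(-c3ccc(O[Si](C)(C)C(C)(C)C)cc3O[Si](C)(C)C(C)(C)C)cc2c(O)c1CC=C(C)C
F7 | step 1 | 2,4,6-trimethoxybenzaldehyde | COc1cc(OC)c(C=O)c(OC)c1
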